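**Retrosynthetic overview**

- The target is traced back through benzyl hydrogenolysis and acid closure of ring C (O1–C2) to a symmetric 2‑acylresorcinol 1,3‑diketone.
- Ring A of that diketone is not taken from an arene. It is cut at C4a–C5 and C4a–C8a, so the terminal carbon of a 1‑aryl‑1,3‑butanedione is acylated twice by a symmetric five‑carbon diester that already carries the C6, C7 and C8 oxygens.
- The strategy rests on the local mirror symmetry of ring A through C4a and C7: C5 (OH) and C8a (O1) are both oxygen‑bearing carbons of carboxyl origin flanking C4a, and C6, C7 and C8 each carry OMe. Either phenol can therefore close ring C and the 5‑OH is left free.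
- The diester comes from dimethyl 3‑oxopentanedioate (diazo transfer, O–H insertion, ketalization); the diketone comes from acetosyringone (benzylation, Claisen condensation).
- Ring order: ring B is bought in, ring A is formed in step 6, ring C in step 7.

Key step: step 6

Assumption (remark on the chemistry): the five‑carbon diester enters the ring‑forming step with the future C7 as a dimethyl ketal, not as the enol ether, because a 3‑alkoxyglutaconate has a vinylogous malonate C–H that would protonate the diketone dianion before it could acylate; the ketal loses methanol after ring closure and gives the same C7–OMe arene. The 2,4‑dimethoxy diesters and the two unisolated key‑step intermediates are diastereomer mixtures whose stereocentres all vanish on aromatization, so no configuration is specified.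

**Step 1**
Reactants: 1 dimethyl 3-oxopentanedioate
Product: 2 dimethyl 2,4-bis(diazo)-3-oxopentanedioate
Conditions: 4-acetamidobenzenesulfonyl azide (2.2 equiv), Et3N, MeCN, 0 °C → rt (2 kept in solution or handled in small portions behind a shield)
Reagents that add atoms: 4-acetamidobenzenesulfonyl azide, CC(=O)Nc1ccc(cc1)S(=O)(=O)N=[N+]=[N-]
Why: Regitz diazo transfer; each methylene of 1 lies between a ketone and an ester, so the amine enolizes it and the sulfonyl azide should deliver N2 to carbon on both sides.

**Step 2**
Reactants: 2 dimethyl 2,4-bis(diazo)-3-oxopentanedioate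
Product: 3 dimethyl 2,4-dimethoxy-3-oxopentanedioate
Conditions: Rh2(OAc)4 (2 mol%), dry MeOH (excess), 1,2-dichloroethane, 60 °C
Reagents that add atoms: methanol, CO
Why: Rh‑carbenoid O–H insertion; each diazo group should become an electrophilic carbenoid that excess methanol captures through an oxonium ylide, the standard route to 2‑alkoxy‑1,3‑dicarbonyl compounds, and no configuration needs control.

**Step 3**
Reactants: 3 dimethyl 2,4-dimethoxy-3-oxopentanedioate
Product: 4 dimethyl 2,3,3,4-tetramethoxypentanedioate
Conditions: HC(OMe)3, MeOH, H2SO4 (cat.), rt → 50 °C; NaOMe to neutral before concentration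
Reagents that add atoms: trimethyl orthoformate, COC(OC)OC; methanol, CO
Why: Acid‑catalysed ketalization with orthoformate as water scavenger; the two α‑methoxy ester groups make the ketone electron‑poor and favour the tetrahedral ketal, while the crowded tetrasubstituted enol ether is disfavoured in methanol, and neutralization before concentration should keep the ketal from losing methanol.

**Step 4**
Reactants: 5 acetosyringone; 6 benzyl bromide
Product: 7 1-[4-(benzyloxy)-3,5-dimethoxyphenyl]ethan-1-one
Conditions: K2CO3, DMF, 60 °C
Reagents that add atoms: none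
Why: Williamson ether synthesis; the phenoxide of 5 should be O‑alkylated by the benzylic bromide (SN2), the flanking methoxy groups slowing but not blocking the reaction.

**Step 5**
Reactants: 7 1-[4-(benzyloxy)-3,5-dimethoxyphenyl]ethan-1-one; 8 ethyl acetate
Product: 9 1-[4-(benzyloxy)-3,5-dimethoxyphenyl]butane-1,3-dione
Conditions: NaH (2.5 equiv), EtOAc (excess), THF, reflux; aq. HCl
Reagents that add atoms: none
Why: Crossed Claisen condensation; the sodium enolate of the aryl methyl ketone is acetylated by ethyl acetate and the equilibrium is pulled through by deprotonation of the 1,3‑diketone, the classical route to 1‑arylbutane‑1,3‑diones.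

**Step 6**
Reactants: 9 1-[4-(benzyloxy)-3,5-dimethoxyphenyl]butane-1,3-dione (2 equiv); 4 dimethyl 2,3,3,4-tetramethoxypentanedioate (1 equiv)
Product: 12 1-[4-(benzyloxy)-3,5-dimethoxyphenyl]-3-(2,6-dihydroxy-3,4,5-trimethoxyphenyl)propane-1,3-dione, via triketo ester 10 (not isolated), via acylcyclohexanedione ketal 11 (not isolated)
Conditions: 9, LiN(iPr)2 (2.05 equiv per 9), THF, −78 → 0 °C; 4, −78 → −20 °C; NaOMe, MeOH, 50 °C; HCl/MeOH (anhydrous), 0 °C → rt; surplus 9 recovered
Reagents that add atoms: none
Why: Proposed new method: the terminal carbanion of the dilithio dianion of 9 (the future C4a) should add to one ester carbonyl of 4 and expel methoxide (Claisen condensation) to give triketo ester 10, which the second equivalent of dianion deprotonates at once; in NaOMe/MeOH the now doubly activated C4a carbanion acylates the remaining ester to give triacylmethane 11, and anhydrous acid then removes one methanol from the C7 ketal, after which two enolizations deliver the arene without any oxidant. The closest known reaction types are the acylation of 1,3‑diketone dianions at the terminal carbon by aliphatic and aromatic esters to give 1,3,5‑triketones, and the Dieckmann‑type closure of 5,7‑dioxo esters and 3,5,7‑triketo esters to 2‑acylcyclohexane‑1,3‑diones and acylphloroglucinols; what is new is that one fully oxygenated diester acylates the same carbon twice. Ring A is closed in the second acylation by 6‑exo‑trig attack of C4a on the ester carbonyl that becomes C8a, C4a–C5 having been made in the intermolecular event. No stereocentre remains: the two methoxy‑bearing stereocentres carried by 4, 10 and 11 are erased on aromatization, so every diastereomer converges on 12. The step needs carbonyl addition to win over α‑deprotonation of 4 with β‑loss of methoxide, which is helped by lithium chelation of the α‑methoxy ester and by the ketal leaving only ordinary ester α‑hydrogens, and it needs closure through carbon, not through enolate oxygen or by aldol addition to a ketone, which the strongly basic medium should secure because the ketone carbonyls are masked as enolates and the triacylmethanide of 11 is the thermodynamic sink. Acidification is kept anhydrous so that the C7 ketal eliminates methanol and is not hydrolysed to a C7 hydroxyl, and the local symmetry of ring A makes the order of the two acylations immaterial.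

**Step 7**
Reactants: 12 1-[4-(benzyloxy)-3,5-dimethoxyphenyl]-3-(2,6-dihydroxy-3,4,5-trimethoxyphenyl)propane-1,3-dione
Product: 13 2-[4-(benzyloxy)-3,5-dimethoxyphenyl]-5-hydroxy-6,7,8-trimethoxy-4H-chromen-4-one
Conditions: H2SO4 (cat.), AcOH, 60 °C
Reagents that add atoms: none
Why: Acid‑catalysed cyclodehydration of an o‑hydroxyaryl 1,3‑diketone (the closing stage of the Baker–Venkataraman flavone synthesis); either of the two equivalent phenols adds to the aryl ketone and loss of water forms ring C, leaving the other phenol as the chelated 5‑OH, while catalytic acid at moderate temperature should spare the benzyl ether.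

**Step 8**
Reactants: 13 2-[4-(benzyloxy)-3,5-dimethoxyphenyl]-5-hydroxy-6,7,8-trimethoxy-4H-chromen-4-one
Product: 14 5-hydroxy-2-(4-hydroxy-3,5-dimethoxyphenyl)-6,7,8-trimethoxy-4H-chromen-4-one (5,4'-dihydroxy-6,7,8,3',5'-pentamethoxyflavone)
Conditions: H2 (1 atm), Pd/C, EtOAc/MeOH, rt
Reagents that add atoms: none
Why: Catalytic hydrogenolysis of the benzyl aryl ether, which at ambient pressure should leave the chromone C2=C3 bond, the aryl methyl ethers and the 5‑OH untouched.

**Compound list**

1 | dimethyl 3-oxopentanedioate | COC(=O)CC(=O)CC(=O)OC | starting material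
2 | dimethyl 2,4-bis(diazo)-3-oxopentanedioate | COC(=O)C(=[N+]=[N-])C(=O)C(=[N+]=[N-])C(=O)OC | intermediate
3 | dimethyl 2,4-dimethoxy-3-oxopentanedioate (diastereomer mixture) | COC(=O)C(OC)C(=O)C(OC)C(=O)OC | intermediate
4 | dimethyl 2,3,3,4-tetramethoxypentanedioate (diastereomer mixture) | COC(=O)C(OC)C(OC)(OC)C(OC)C(=O)OC | intermediate
5 | acetosyringone, 1-(4-hydroxy-3,5-dimethoxyphenyl)ethan-1-one | CC(=O)c1cc(OC)c(O)c(OC)c1 | starting material
6 | benzyl bromide | BrCc1ccccc1 | starting material
7 | 1-[4-(benzyloxy)-3,5-dimethoxyphenyl]ethan-1-one | CC(=O)c1cc(OC)c(OCc2ccccc2)c(OC)c1 | intermediate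
8 | ethyl acetate | CCOC(C)=O | starting material
9 | 1-[4-(benzyloxy)-3,5-dimethoxyphenyl]butane-1,3-dione | CC(=O)CC(=O)c1cc(OC)c(OCc2ccccc2)c(OC)c1 | intermediate
10 | methyl 9-[4-(benzyloxy)-3,5-dimethoxyphenyl]-2,3,3,4-tetramethoxy-5,7,9-trioxononanoate (diastereomer mixture, not isolated) | COC(=O)C(OC)C(OC)(OC)C(OC)C(=O)CC(=O)CC(=O)c1cc(OC)c(OCc2ccccc2)c(OC)c1 | intermediate
11 | 2-{3-[4-(benzyloxy)-3,5-dimethoxyphenyl]-3-oxopropanoyl}-4,5,5,6-tetramethoxycyclohexane-1,3-dione (diastereomer mixture, not isolated) | COC1C(=O)C(C(=O)CC(=O)c2cc(OC)c(OCc3ccccc3)c(OC)c2)C(=O)C(OC)C1(OC)OC | intermediate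
12 | 1-[4-(benzyloxy)-3,5-dimethoxyphenyl]-3-(2,6-dihydroxy-3,4,5-trimethoxyphenyl)propane-1,3-dione | COc1cc(C(=O)CC(=O)c2c(O)c(OC)c(OC)c(OC)c2O)cc(OC)c1OCc1ccccc1 | intermediate
13 | 2-[4-(benzyloxy)-3,5-dimethoxyphenyl]-5-hydroxy-6,7,8-trimethoxy-4H-chromen-4-one | COc1cc(-c2cc(=O)c3c(O)c(OC)c(OC)c(OC)c3o2)cc(OC)c1OCc1ccccc1 | intermediate
14 | 5-hydroxy-2-(4-hydroxy-3,5-dimethoxyphenyl)-6,7,8-trimethoxy-4H-chromen-4-one | COc1cc(-c2cc(=O)c3c(O)c(OC)c(OC)c(OC)c3o2)cc(OC)c1O | target

**Step count**

Total steps: 8. Longest linear sequence: 6 (steps 1, 2, 3, 6, 7, 8).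

**Steps most likely to fail**

1. Step 6 (proposed new method). The dianion may act as a base on the α‑hydrogens of 4, with β‑loss of methoxide, faster than it adds to the ester carbonyl. The triketo ester may also fail to close through carbon (lactonization through enolate oxygen, aldol closure, or pyranone formation on acidification), or a second dianion may attack the remaining ester. The fallback takes ring A from a preformed arene by the classical chalcone route and sets out from benzyl bromide 6. O‑Benzylation of commercial syringaldehyde (K2CO3, DMF) should give 4-(benzyloxy)-3,5-dimethoxybenzaldehyde F1. Commercial 1-(6-hydroxy-2,3,4-trimethoxyphenyl)ethan-1-one would be brominated at its only free ring position (Br2, AcOH) to 1-(3-bromo-2-hydroxy-4,5,6-trimethoxyphenyl)ethan-1-one F2, and copper‑mediated methoxylation (NaOMe, CuBr, DMF/MeOH, 110 °C) should give 1-(2-hydroxy-3,4,5,6-tetramethoxyphenyl)ethan-1-one F3. Claisen–Schmidt condensation of the two halves (KOH, EtOH, rt) should give (E)-3-[4-(benzyloxy)-3,5-dimethoxyphenyl]-1-(2-hydroxy-3,4,5,6-tetramethoxyphenyl)prop-2-en-1-one F4, and oxidative cyclization (I2 cat., DMSO, 130 °C) should give 2-[4-(benzyloxy)-3,5-dimethoxyphenyl]-5,6,7,8-tetramethoxy-4H-chromen-4-one F5. BCl3 (CH2Cl2, −78 → 0 °C) should then cleave the chelated 5‑methyl ether and the benzyl ether together, so the fallback comes back to the route at target 14.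

2. Step 3. Ketal formation may stall at the hindered, electron‑poor carbonyl, or the ketal may lose methanol to the enol ether during acid‑catalysed equilibration or isolation. The fallback builds the ketal kinetically by addition to the alkene instead of to the carbonyl and sets out from 3. Forcing O‑methylation (HC(OMe)3, H2SO4 cat., 110 °C with removal of methanol) should give dimethyl (Z)-2,3,4-trimethoxypent-2-enedioate F6 (either alkene isomer serves). Bromomethoxylation (NBS, MeOH, 0 °C) should place bromine at C2 and methanol at the oxocarbenium carbon C3 to give dimethyl 2-bromo-2,3,3,4-tetramethoxypentanedioate F7. Radical debromination (Bu3SnH, AIBN, benzene, 80 °C) then comes back to the route at 4.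

3. Step 2. The twofold insertion may be spoiled by carbene dimerization, capture of adventitious water (α‑hydroxy by‑products) or a sluggish second insertion. The fallback introduces the C2 and C4 oxygens by enolate oxidation after the ketal is in place and sets out from 1. Ketalization of the unhindered ketone (HC(OMe)3, MeOH, H2SO4 cat.) should give dimethyl 3,3-dimethoxypentanedioate F8. One round of LiN(iPr)2, THF, −78 °C followed by 2-(phenylsulfonyl)-3-phenyloxaziridine should give dimethyl 2-hydroxy-3,3-dimethoxypentanedioate F9, and a second round with an extra equivalent of base should give dimethyl 2,4-dihydroxy-3,3-dimethoxypentanedioate F10. O‑Methylation (MeI, Ag2O, MeCN) comes back to the route at 4, bypassing 2 and 3.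

**Further compounds**

F1 | step 6 | 4-(benzyloxy)-3,5-dimethoxybenzaldehyde | COc1cc(C=O)cc(OC)c1OCc1ccccc1
F2 | step 6 | 1-(3-bromo-2-hydroxy-4,5,6-trimethoxyphenyl)ethan-1-one | CC(=O)c1c(O)c(Br)c(OC)c(OC)c1OC
F3 | step 6 | 1-(2-hydroxy-3,4,5,6-tetramethoxyphenyl)ethan-1-one | CC(=O)c1c(O)c(OC)c(OC)c(OC)c1OC
F4 | step 6 | (E)-3-[4-(benzyloxy)-3,5-dimethoxyphenyl]-1-(2-hydroxy-3,4,5,6-tetramethoxyphenyl)prop-2-en-1-one | COc1cc(/C=C/C(=O)c2c(O)c(OC)c(OC)c(OC)c2OC)cc(OC)c1OCc1ccccc1
F5 | step 6 | 2-[4-(benzyloxy)-3,5-dimethoxyphenyl]-5,6,7,8-tetramethoxy-4H-chromen-4-one | COc1cc(-c2cc(=O)c3c(OC)c(OC)c(OC)c(OC)c3o2)cc(OC)c1OCc1ccccc1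
F6 | step 3 | dimethyl (Z)-2,3,4-trimethoxypent-2-enedioate | COC(=O)/C(OC)=C(OC)\C(OC)C(=O)OC
F7 | step 3 | dimethyl 2-bromo-2,3,3,4-tetramethoxypentanedioate | COC(=O)C(Br)(OC)C(OC)(OC)C(OC)C(=O)OC
F8 | step 2 | dimethyl 3,3-dimethoxypentanedioate | COC(=O)CC(OC)(OC)CC(=O)OC
F9 | step 2 | dimethyl 2-hydroxy-3,3-dimethoxypentanedioate | COC(=O)C(O)C(OC)(OC)CC(=O)OC
F10 | step 2 | dimethyl 2,4-dihydroxy-3,3-dimethoxypentanedioate | COC(=O)C(O)C(OC)(OC)C(O)C(=O)OC
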